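**Retrosynthetic overview**

- Enabling feature: without the acetyl group, the anti-1,3-diol C3–C4–C5 (both carbinol carbons R) has a C2 axis through C4. O3/O5, C2/C6, C1/C7 and the two catechol rings are therefore pairwise homotopic.
- Last disconnections: the four phenols are masked as benzyl ethers to the end. The single acetate comes from a cyclic orthoacetate across O3/O5, and either mode of opening gives the same monoacetate.
- Key disconnection: both benzylic CH2–CH2 bonds (C6–C7 and its twin C1–C2) are cut at once. Each CH2(6)–CH(5)–O unit is a latent terminal oxirane, which leads to (S,S)-1,2:4,5-diepoxypentane and two 3,4-bis(benzyloxy)benzyl Grignard units.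
- The diepoxide comes from pentane-2,4-dione by acyl exchange to the 1,5-dichloro dione, (R)-BINAP–Ru hydrogenation (sets both stereocentres) and base closure.
- Rings: both arenes are bought. Only temporary rings are formed: two oxiranes (closed in step 3, opened in step 5), then one 1,3-dioxane orthoester (closed and opened in step 6).

Key step: step 5

Remark: the chain is numbered with C3 as the acetoxy carbon and C5 as the free carbinol carbon; both read R from the SMILES, which is the anti (C2-symmetric) diol series, and 3,4-bis(benzyloxy)benzyl chloride is taken as a catalogue compound.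

**Step 1**
Reactants: 1 pentane-2,4-dione (acetylacetone); 2 chloroacetyl chloride
Product: 3 1,5-dichloropentane-2,4-dione
Conditions: AlCl3 (excess), 2 (excess), PhNO2, 55–60 °C, AcCl allowed to distil off; ice/aq HCl; vacuum distillation
Reagents that add atoms: none
Why: AlCl3-mediated reversible C-acylation/deacylation of a β-diketone (acyl exchange), in which the aluminium chelate of 1 is acylated by 2 at the central carbon to a triacylmethane that sheds acetyl chloride, and loss of this low-boiling chloride drives the replacement of both acetyl groups by chloroacetyl groups.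

**Step 2**
Reactants: 3 1,5-dichloropentane-2,4-dione
Product: 4 (2S,4S)-1,5-dichloropentane-2,4-diol
Conditions: H2 (ca. 85 atm), [RuCl2((R)-BINAP)]2·NEt3 (cat.), MeOH, 80–100 °C; recrystallisation
Reagents that add atoms: none
Why: Noyori asymmetric hydrogenation of a β-diketone, in which chelation of the 1,3-dioxygen unit to the (R)-BINAP–Ru hydride fixes the face of each C=O so that both carbinol carbons are set under catalyst control in the spatial sense that turns 1 into (R,R)-pentane-2,4-diol (descriptor S here because CH2Cl outranks the central CH2), while a wrong-handed first reduction is diverted into the meso diol (Horeau-type amplification) that recrystallisation removes.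

**Step 3**
Reactants: 4 (2S,4S)-1,5-dichloropentane-2,4-diol
Product: 5 (2S,4S)-1,2:4,5-diepoxypentane [(2S,2'S)-2,2'-methylenebis(oxirane)]
Conditions: KOH (powder), Et2O, rt; distillation
Reagents that add atoms: none
Why: Double intramolecular Williamson closure (3-exo-tet) of the two chlorohydrins, in which only O–H and primary C–Cl bonds react, so that both stereocentres are carried over unchanged as S.

**Step 4**
Reactants: 6 3,4-bis(benzyloxy)benzyl chloride
Product: 7 3,4-bis(benzyloxy)benzylmagnesium chloride (titrated solution, used directly)
Conditions: Mg turnings (excess, I2-activated), 2-MeTHF, 0 °C, slow addition at high dilution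
Reagents that add atoms: magnesium [Mg]
Why: Grignard formation by insertion of magnesium into the benzylic C–Cl bond, with excess metal, slow addition, low temperature and 2-MeTHF holding back Wurtz homocoupling, while the aryl benzyl ethers are inert to the reagent.

**Step 5**
Reactants: 5 (2S,4S)-1,2:4,5-diepoxypentane; 7 3,4-bis(benzyloxy)benzylmagnesium chloride (3 equiv)
Product: 10 (3R,5R)-1,7-bis[3,4-bis(benzyloxy)phenyl]heptane-3,5-diol, via epoxy alkoxide 8 (not isolated), via bis-alkoxide 9 (not isolated)
Conditions: CuI (10–20 mol %), THF/2-MeTHF, −40 to 0 °C; sat. aq NH4Cl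
Reagents that add atoms: none
Why: Transmetalation of 7 gives a benzylcopper(I) ate species that attacks the unsubstituted CH2 of one oxirane of 5 in an SN2 manner to give 8, and the same event on the remaining oxirane joins the second ArCH2 unit to the large epoxy alkoxide fragment and gives 9, so that two benzylic CH2–CH2 bonds, both free carbinols and the whole 1,7-diarylheptane skeleton arise in one flask from a C5 precursor. The closest known reaction type is the copper(I)-catalysed Grignard opening of terminal epoxides, used two-directionally on C2-symmetric 1,2:4,5-diepoxypentane. No ring is closed and two oxiranes are opened. No stereocentre is created, because the C–O bonds at the two oxirane CH carbons are never touched and their configuration passes unchanged into C3 and C5, the descriptor changing from S to R only because the CIP order of the two CH2 neighbours is reversed. The step needs attack at the terminal and not the internal oxirane carbon, which the steric difference between CH2 and CH and the soft copper nucleophile secure, and it needs bond formation through the benzylic carbon and not the ortho ring carbon, which copper catalysis favours. The C2 axis makes the two oxiranes homotopic so that the order of the openings is of no consequence, and the magnesium alkoxide of 8 is too poor a nucleophile at or below 0 °C to close an oxetane or a tetrahydrofuran onto the second oxirane.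

**Step 6**
Reactants: 10 (3R,5R)-1,7-bis[3,4-bis(benzyloxy)phenyl]heptane-3,5-diol
Product: 12 (3R,5R)-1,7-bis[3,4-bis(benzyloxy)phenyl]-5-hydroxyheptan-3-yl acetate, via cyclic orthoacetate 11 (not isolated)
Conditions: MeC(OMe)3, CSA (cat.), CH2Cl2, rt; then 80% aq AcOH, rt
Reagents that add atoms: trimethyl orthoacetate COC(C)(OC)OC; water O
Why: Monoacylation of a diol through a cyclic orthoester, in which acid-catalysed exchange ties O3 and O5 into 1,3-dioxane 11, whose hydrolysis via the 1,3-dioxan-2-ylium ion can release one acetate only, and because O3 and O5 are homotopic either mode of opening (and any later 1,3-acyl shift) gives the same compound with both stereocentres untouched.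

**Step 7**
Reactants: 12 (3R,5R)-1,7-bis[3,4-bis(benzyloxy)phenyl]-5-hydroxyheptan-3-yl acetate
Product: 13 (3R,5R)-1,7-bis(3,4-dihydroxyphenyl)-5-hydroxyheptan-3-yl acetate (target)
Conditions: H2 (1 atm), 10% Pd/C, EtOAc–THF, rt; filtration and concentration under argon
Reagents that add atoms: none
Why: Catalytic hydrogenolysis of the four aryl benzyl ethers under neutral conditions, which leaves the acetate, the secondary alcohol and both stereocentres alone because the chain carries no benzylic C–O bond.

**Compound list**

1 | pentane-2,4-dione | CC(=O)CC(C)=O | starting material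
2 | chloroacetyl chloride | ClCC(Cl)=O | starting material
3 | 1,5-dichloropentane-2,4-dione | ClCC(=O)CC(=O)CCl | intermediate
4 | (2S,4S)-1,5-dichloropentane-2,4-diol | O[C@H](CCl)C[C@H](O)CCl | intermediate
5 | (2S,4S)-1,2:4,5-diepoxypentane | C1O[C@H]1C[C@H]1CO1 | intermediate
6 | 3,4-bis(benzyloxy)benzyl chloride | ClCc1ccc(OCc2ccccc2)c(OCc2ccccc2)c1 | starting material
7 | 3,4-bis(benzyloxy)benzylmagnesium chloride | Cl[Mg]Cc1ccc(OCc2ccccc2)c(OCc2ccccc2)c1 | intermediate
8 | chloromagnesium (2R)-4-[3,4-bis(benzyloxy)phenyl]-1-[(2S)-oxiran-2-yl]butan-2-olate | Cl[Mg]O[C@H](CCc1ccc(OCc2ccccc2)c(OCc2ccccc2)c1)C[C@H]1CO1 | intermediate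
9 | bis(chloromagnesium) (3R,5R)-1,7-bis[3,4-bis(benzyloxy)phenyl]heptane-3,5-diolate | Cl[Mg]O[C@H](CCc1ccc(OCc2ccccc2)c(OCc2ccccc2)c1)C[C@H](O[Mg]Cl)CCc1ccc(OCc2ccccc2)c(OCc2ccccc2)c1 | intermediate
10 | (3R,5R)-1,7-bis[3,4-bis(benzyloxy)phenyl]heptane-3,5-diol | O[C@H](CCc1ccc(OCc2ccccc2)c(OCc2ccccc2)c1)C[C@H](O)CCc1ccc(OCc2ccccc2)c(OCc2ccccc2)c1 | intermediate
11 | (4R,6R)-4,6-bis{2-[3,4-bis(benzyloxy)phenyl]ethyl}-2-methoxy-2-methyl-1,3-dioxane | COC1(C)O[C@H](CCc2ccc(OCc3ccccc3)c(OCc3ccccc3)c2)C[C@@H](CCc2ccc(OCc3ccccc3)c(OCc3ccccc3)c2)O1 | intermediate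
12 | (3R,5R)-1,7-bis[3,4-bis(benzyloxy)phenyl]-5-hydroxyheptan-3-yl acetate | CC(=O)O[C@H](CCc1ccc(OCc2ccccc2)c(OCc2ccccc2)c1)C[C@H](O)CCc1ccc(OCc2ccccc2)c(OCc2ccccc2)c1 | intermediate
13 | (3R,5R)-1,7-bis(3,4-dihydroxyphenyl)-5-hydroxyheptan-3-yl acetate | CC(=O)O[C@H](CCc1ccc(O)c(O)c1)C[C@H](O)CCc1ccc(O)c(O)c1 | target

**Total step count:** 7. **Longest linear sequence:** 6 steps (1, 2, 3, 5, 6, 7). The aryl branch enters through step 4.

**Steps most likely to fail**

**Step 5.** Three things may go wrong:
- magnesium chloride opens the oxiranes to chlorohydrins;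
- the reaction stalls after the first opening;
- the benzyl reagent attacks through its ortho ring carbon.

The fallback sets out from 1 and 6 and comes back at 10. It forms the same C–C bonds with inverted polarity, the C5 unit acting as the nucleophile.
- Dione 1 is converted with LDA (2 equiv, THF, 0 °C) into its 1,3-dianion. This is alkylated at the terminal carbon by 6 to give 6-[3,4-bis(benzyloxy)phenyl]hexane-2,4-dione F1 as its enolate.
- One further equivalent of LDA regenerates a dianion at the remaining methyl group. A second equivalent of 6 then gives 1,7-bis[3,4-bis(benzyloxy)phenyl]heptane-3,5-dione F2.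
- Noyori hydrogenation of F2 with an (R)-BINAP–Ru catalyst (H2, MeOH–CH2Cl2) should set C3 and C5 as R,R and lead to 10.
- This path also bypasses steps 1 to 4.

**Step 4.** Wurtz-type homocoupling of the electron-rich benzylic chloride at the metal surface may leave too little active reagent. The fallback sets out from 6 and comes back at 10. It replaces the organomagnesium by a carbanion stabilised with a removable sulfonyl group.
- Chloride 6 and sodium benzenesulfinate (DMF, rt) give 1,2-bis(benzyloxy)-4-[(phenylsulfonyl)methyl]benzene F3.
- Deprotonation (n-BuLi, THF–DMPU, −78 °C) and addition of 5 (0.45 equiv, warming to rt) open both oxiranes at the terminal carbon. The product is (3S,5S)-1,7-bis[3,4-bis(benzyloxy)phenyl]-1,7-bis(phenylsulfonyl)heptane-3,5-diol F4, a mixture of epimers at the two sulfonyl-bearing carbons. Its carbinol carbons have the same spatial arrangement as in 10; the descriptor changes only through the CIP rank of sulfur.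
- Reductive desulfonylation (Mg, MeOH, or Na/Hg, Na2HPO4, MeOH) erases these two centres and funnels all epimers into 10.

**Step 6.** Closure of the six-membered orthoester on an anti-diol forces one side chain axial or the ring into a twist form. It may therefore be slow, so that acyclic mixed orthoesters form and hydrolysis returns diol or gives double acetylation. The fallback sets out from 10 and comes back at 12.
- Dibutyltin oxide (toluene, reflux, water removal) gives (4R,6R)-2,2-dibutyl-4,6-bis{2-[3,4-bis(benzyloxy)phenyl]ethyl}-1,3,2-dioxastanninane F5.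
- Acetyl chloride (1 equiv, CH2Cl2, 0 °C) acylates one Sn–O bond and leaves the other oxygen as a deactivated chlorostannyl alkoxide. Aqueous work-up then releases 12.

**Further compounds**

F1 | step 5 | 6-[3,4-bis(benzyloxy)phenyl]hexane-2,4-dione | CC(=O)CC(=O)CCc1ccc(OCc2ccccc2)c(OCc2ccccc2)c1
F2 | step 5 | 1,7-bis[3,4-bis(benzyloxy)phenyl]heptane-3,5-dione | O=C(CCc1ccc(OCc2ccccc2)c(OCc2ccccc2)c1)CC(=O)CCc1ccc(OCc2ccccc2)c(OCc2ccccc2)c1
F3 | step 4 | 1,2-bis(benzyloxy)-4-[(phenylsulfonyl)methyl]benzene | O=S(=O)(Cc1ccc(OCc2ccccc2)c(OCc2ccccc2)c1)c1ccccc1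
F4 | step 4 | (3S,5S)-1,7-bis[3,4-bis(benzyloxy)phenyl]-1,7-bis(phenylsulfonyl)heptane-3,5-diol (epimers at C1 and C7) | O[C@H](CC(c1ccc(OCc2ccccc2)c(OCc2ccccc2)c1)S(=O)(=O)c1ccccc1)C[C@H](O)CC(c1ccc(OCc2ccccc2)c(OCc2ccccc2)c1)S(=O)(=O)c1ccccc1
F5 | step 6 | (4R,6R)-2,2-dibutyl-4,6-bis{2-[3,4-bis(benzyloxy)phenyl]ethyl}-1,3,2-dioxastanninane | CCCC[Sn]1(CCCC)O[C@H](CCc2ccc(OCc3ccccc3)c(OCc3ccccc3)c2)C[C@@H](CCc2ccc(OCc3ccccc3)c(OCc3ccccc3)c2)O1
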